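# Proposed synthesis of CNP0150993.1, (2S)-5,7-dihydroxy-2-(4-hydroxyphenyl)-6-[(1E,3S)-3,7-dimethylocta-1,6-dien-1-yl]chroman-4-one

## Analysis of the target

The target is a flavanone. Ring A is a benzene ring with oxygen on C5, C7 and C8a, ring C is the dihydropyranone (O1, C2, C3, C4, C4a, C8a), and ring B is a 4-hydroxyphenyl group on C2. C6, the carbon between the two phenolic oxygens, carries a (1E,3S)-3,7-dimethylocta-1,6-dienyl chain. There are two stereocentres, C2 (S) and C3' (S). They are separated by ring A and the C1'=C2' double bond, cannot control each other, and must be set independently. C2 is the fragile one: it is benzylic, bonded to O1 and β to the C4 carbonyl, so base opens ring C by a retro-oxa-Michael reaction and acid can ionise C2–O1, the more easily the stronger the donor on ring B. The chain adds an ortho-hydroxystyrene and a trisubstituted alkene, both of which cyclise onto the neighbouring phenols under Brønsted or Lewis acid. The main difficulty is regiochemical: C6 and C8 of a 5,7-dioxygenated flavanone are electronically alike and differ only in their relation to ring C, so substitution of a finished flavanone is unreliable. The feature that removes this problem is that C6 is para to C8a. If ring C is closed onto an aryl ether whose future C6 substituent sits para to the ether oxygen and between two identical oxygen substituents, the two carbons ortho to the ether oxygen (the future C4a and C8) are mirror images, and closure at either gives the 6-substituted flavanone.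

## Retrosynthetic reasoning

**23 from 22 (O–acetyl bond on ring B).** The last step should be the mildest one, because 23 tolerates neither acid (chain) nor base (ring C). An acetate on the ring B oxygen is therefore carried to the end. As an ester it also keeps ring B a weak donor throughout, which protects C2–O1 against ionisation, and it can be removed at near-neutral pH.

**22 from 17 and 21 (C6–C1').** This is the only bond between ring A and the chain, and it joins two sp2 carbons. Cutting it makes the route convergent and keeps the acid-labile chain out of every acidic step. The forward reaction is a Stille coupling of a hindered, electron-rich aryl bromide flanked by two free hydroxyl groups with an (E)-alkenylstannane. It must run without base, because ring C of 17 opens under base, and it must keep the alkene geometry.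

**21 from 20, and 20 from 18 (C–Sn bond, then the alkyne).** Aldehyde 18 already holds all ten carbons of the chain and its C3 stereocentre. Its C1 and C2 must become C1' and C2', so the CH2–CHO unit is converted into C≡CH through enol sulfonate 19, with no carbon added or lost. Syn-hydrostannylation of 20 then sets the (E) geometry. C3 is never part of a reacting centre.

**17 from 16 (two O–benzyl bonds).** Benzyl ethers are good donors for the ring closure and can be cleaved by a Lewis acid at low temperature. Hydrogenolysis is excluded by the C–Br bond. The cleavage is placed before the chain is attached, because the chain would not survive a Lewis acid.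

**16 from 14 through 15 (C4–C4a, the key disconnection).** Cutting the aryl ketone bond opens ring C to a 3-aryloxy-3-arylpropanoic acid whose aryloxy ring has a mirror plane through the ether carbon and the C–Br carbon. The forward Friedel–Crafts acylation therefore has only one possible regiochemical outcome, and bromine ends at C6 without any directing or blocking group. The reaction must activate the acid mildly enough that the C2–O1 bond neither ionises nor eliminates.

**14 from 13, and 13 from 6 and 12 (O1–C2).** The aryl ether bond is made by SN2 displacement at the benzylic carbon with inversion, so the (R)-carbinol 12 gives the (S)-ether. The acid is carried as a tert-butyl ester and freed by acid, because hydroxide or alkoxide would expel the aryloxide β to the carbonyl group.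

**12 from 11, and 11 from 7 and 8 (C2–H, then C3–C4).** The carbinol stereocentre comes from catalytic asymmetric hydrogenation of β-keto ester 11. Ester 11 is assembled from acid 7 and malonate half-ester salt 8 under conditions that spare the aryl acetate.

**6 from 1 through 2, 3, 4 and 5 (C–O in place of C–C at the ring carbon para to bromine).** Acid 1 already has bromine between two oxygens and a one-carbon substituent para to it, so the symmetric pattern is bought rather than made. The carboxyl carbon is replaced by oxygen through a Baeyer–Villiger oxidation. The acetyl group of 4, and not a formyl group, is chosen as the partner of the migrating ring. The ring has its oxygens meta and its bromine para to the migrating carbon; such a ring out-migrates methyl but would not be expected to out-migrate hydride.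

## Alternatives that were turned down

**Alternative 1:** Ring A is disconnected last, at C8–C8a and C4a–C5. The fragments are the (S)-5-bromo-2-aryl-2,3-dihydropyran-4-one A2 and the 1-methoxy-1,3-bis(trimethylsilyloxy)butadiene A3, which already carries the chain on its C2. In the forward step the terminal carbon of A3 adds to C8a, the enolate carbon C4a closes onto the ketene acetal carbon, and loss of HBr and methoxytrimethylsilane aromatises ring A to give A1, the 4'-silyl ether of the target.
- For it: the route is shorter and more convergent than the chosen one. The chain is fixed at C6 by the constitution of A3, so no coupling at a crowded ring carbon is needed, ring A needs no protecting groups, and A2 is accessible by a catalytic asymmetric hetero-Diels–Alder reaction and bromination. On step economy this alternative is stronger.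
- Against it: the double enolisation needed to make A3 puts C3'–H at a vinylogous acidic position, which threatens the C3' configuration and the alkene geometry. After the first C–C bond is formed, the enolate at C4a can expel O1 by E1cB, whereas bromine sits on the enolate carbon itself and cannot leave that way. Ring C may therefore open before ring A aromatises, and C2 then loses its ring. The Lewis acid needed (TiCl4 or Me3SiOTf) meets the acid-labile chain.
- Comparison: the chosen route accepts more steps in exchange for stable intermediates, a ring closure with no mechanistic fork, and introduction of the chain only when nothing acidic remains to be done.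

**Alternative 2:** Ring C is disconnected at C2–C3. The precursor is the α-diazo ketone A5, whose ortho oxygen carries the ring B benzyl group. In the forward step a chiral dirhodium tetracarboxylate such as Rh2(BSP)4 (BSP = N-benzenesulfonylprolinate) generates a carbenoid that inserts into a benzylic O–CH2 bond, closing ring C and giving A4.
- For it: the C2 stereocentre and ring C are formed in one catalytic step, which the chosen strategy cannot match, since it sets C2 two steps before the ring closure. The six-membered insertion is the only one geometrically available, and the C–H bond is activated by oxygen and by the aryl group.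
- Against it: a carbenoid with only a ketone acceptor is very reactive and gives limited enantiocontrol. The ether oxygen can trap it as an oxonium ylide, which diverts material into a rearranged five-membered isomer. A5 has an unsymmetrical ring A: three phenolic oxygens must be differentiated and bromine placed between two specific ones, so the regiochemical problem is only moved to the start. In A4 bromine is flanked by two triisopropylsilyloxy groups, which would hinder the later coupling, and fluoride deprotection is basic enough to endanger ring C.
- Comparison: the chosen route derives the C2 configuration from a hydrogenation and an SN2 inversion, both with predictable outcome, and gets its regiochemistry from symmetry.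

**Alternative 3:** Ring C is disconnected at O1–C8a. The precursor is the (S)-β-hydroxy ketone A7 with fluorine on the future C8a. In the forward step the alkoxide, formed with K2CO3 or Cs2CO3 in DMF, displaces fluoride to give A6, the tris(methoxymethyl) ether of the target.
- For it: the C–O bond at the stereocentre is never made or broken, which is at least as safe as an inversion. The chain is already in place, so no late coupling is needed.
- Against it: a β-hydroxy ketone under carbonate in hot DMF can undergo retro-aldol cleavage and E1cB dehydration. The fluoride sits on a ring with three donors and only one activating acyl group, so the substitution is slow and the side reactions have time. The fully substituted, unsymmetrical ring A of A7 has to be built substituent by substituent. The final removal of three methoxymethyl groups needs acid, which the ortho-hydroxystyrene and the trisubstituted alkene do not tolerate.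
- Comparison: the chosen route ends with a near-neutral deacetylation and needs no regiocontrol on ring A.

Key step: step 8

## Route

Remark: aldehyde 18 is taken to be of high enantiomeric purity, because its C3 becomes C3' of the target and cannot be enriched later.

Step 1
Reactants: 1 4-bromo-3,5-dihydroxybenzoic acid
Product: 2 benzyl 3,5-bis(benzyloxy)-4-bromobenzoate
Conditions: BnBr (3.6 equiv), K2CO3 (4 equiv), DMF, 60 °C
Reagents that add atoms: benzyl bromide, BrCc1ccccc1
Why: Williamson O-alkylation of both phenoxides and esterification of the carboxylate by SN2 on benzyl bromide; the symmetric substrate leaves no regiochemical choice.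

Step 2
Reactants: 2 benzyl 3,5-bis(benzyloxy)-4-bromobenzoate
Product: 4 1-[3,5-bis(benzyloxy)-4-bromophenyl]ethan-1-one, via Weinreb amide 3 (not isolated)
Conditions: MeNH(OMe)·HCl (1.5 equiv), iPrMgCl (3 equiv), THF, −20 °C; then MeMgBr (3 equiv), −20 to 0 °C; aq NH4Cl
Reagents that add atoms: N,O-dimethylhydroxylamine hydrochloride, CNOC.Cl (the N-methoxy-N-methylamino group of 3 only); methylmagnesium bromide, C[Mg]Br
Why: Weinreb ketone synthesis run in one pot: the magnesium amide converts the ester into amide 3, whose chelated tetrahedral adduct with MeMgBr persists until work-up, so addition stops at the methyl ketone. The hindered, electron-rich C–Br bond should not undergo halogen–magnesium exchange at this temperature.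

Step 3
Reactants: 4 1-[3,5-bis(benzyloxy)-4-bromophenyl]ethan-1-one
Product: 6 3,5-bis(benzyloxy)-4-bromophenol, via aryl acetate 5 (not isolated)
Conditions: mCPBA (2.5 equiv), TFA (1 equiv), CH2Cl2, 0 °C to rt, dark; aq Na2S2O3/NaHCO3; then K2CO3, MeOH, rt
Reagents that add atoms: 3-chloroperoxybenzoic acid, OOC(=O)c1cccc(Cl)c1
Why: Baeyer–Villiger oxidation: in the Criegee adduct of an aryl methyl ketone the aryl group migrates in preference to methyl even without ortho or para donors, and acid catalysis compensates for the modest migratory aptitude of this ring. Methanolysis of aryl acetate 5 then frees the phenol; benzyl ethers and the bromide are inert to both stages.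

Step 4
Reactants: 7 4-acetoxybenzoic acid; 8 potassium 3-(tert-butoxy)-3-oxopropanoate
Product: 11 tert-butyl 3-(4-acetoxyphenyl)-3-oxopropanoate, via acid chloride 9 (not isolated), via acylmalonic half ester 10 (not isolated)
Conditions: (COCl)2, DMF (cat.), CH2Cl2, 0 °C to rt, evaporate; then 8, MgCl2, Et3N, MeCN, 0 °C to rt; aq citric acid
Reagents that add atoms: oxalyl chloride, O=C(Cl)C(Cl)=O (the chlorine of 9 only)
Why: Decarboxylative Claisen-type condensation: the magnesium enolate of the malonic half ester is C-acylated by acid chloride 9 and the adduct 10 loses CO2 on acidification. The soft magnesium enolate and triethylamine leave the aryl acetate and the tert-butyl ester intact, whereas a lithium ester enolate would attack the acetate.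

Step 5
Reactants: 11 tert-butyl 3-(4-acetoxyphenyl)-3-oxopropanoate
Product: 12 tert-butyl (R)-3-(4-acetoxyphenyl)-3-hydroxypropanoate
Conditions: H2 (50 bar), RuCl2[(S)-BINAP] (1 mol %), EtOH/CH2Cl2, 40 °C
Reagents that add atoms: none
Why: Noyori asymmetric hydrogenation of a β-keto ester through the chelated ruthenium hydride; (S)-BINAP should deliver hydrogen to the same face as for alkyl β-keto esters, and the descriptor is (R) here only because aryl outranks CH2CO2tBu. The moderate temperature and the co-solvent limit solvolysis of the aryl acetate.

Step 6
Reactants: 6 3,5-bis(benzyloxy)-4-bromophenol; 12 tert-butyl (R)-3-(4-acetoxyphenyl)-3-hydroxypropanoate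
Product: 13 tert-butyl (S)-3-(4-acetoxyphenyl)-3-[3,5-bis(benzyloxy)-4-bromophenoxy]propanoate
Conditions: PPh3 (1.5 equiv), DIAD (1.5 equiv), toluene, 0 °C to rt
Reagents that add atoms: none
Why: Mitsunobu etherification: the phenoxide of 6 displaces the oxyphosphonium group of activated 12 by SN2 with inversion, which turns (R) into the (S) configuration of the future C2. The acetoxy group keeps the benzylic carbon from ionising, and toluene at low temperature should hold back elimination of the activated alcohol.

Step 7
Reactants: 13 tert-butyl (S)-3-(4-acetoxyphenyl)-3-[3,5-bis(benzyloxy)-4-bromophenoxy]propanoate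
Product: 14 (S)-3-(4-acetoxyphenyl)-3-[3,5-bis(benzyloxy)-4-bromophenoxy]propanoic acid
Conditions: TFA/CH2Cl2 (1:4), 0 °C to rt; co-evaporation with toluene
Reagents that add atoms: none
Why: Acidolysis of the tert-butyl ester (E1 loss of the tert-butyl cation as 2-methylpropene) frees the acid without base, which would expel the aryloxide by E1cB. The benzylic ether should survive because the adjacent cation would be destabilised by the acetoxy-substituted ring and the β-carboxyl group.

Step 8
Reactants: 14 (S)-3-(4-acetoxyphenyl)-3-[3,5-bis(benzyloxy)-4-bromophenoxy]propanoic acid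
Product: 16 (2S)-2-(4-acetoxyphenyl)-5,7-bis(benzyloxy)-6-bromochroman-4-one, via mixed anhydride 15 (not isolated)
Conditions: (CF3CO)2O (3 equiv), CH2Cl2, 0 °C to rt
Reagents that add atoms: trifluoroacetic anhydride, O=C(OC(=O)C(F)(F)F)C(F)(F)F (the trifluoroacetyl group of 15 only; no atom of it remains in 16)
Why: Trifluoroacetic anhydride converts acid 14 into mixed anhydride 15, whose non-fluorinated acyl group, activated by the trifluoroacetic acid set free, is attacked by the ring A carbon ortho to the ether oxygen; loss of a proton from the Wheland intermediate gives the aryl ketone and forms C4–C4a (intramolecular Friedel–Crafts acylation). The closest known reaction type is the anhydride-mediated cyclisation of 3-aryloxypropanoic acids to chroman-4-ones. Ring C closes in the 6-exo-trig mode at the acyl carbon through a six-membered transition state. No stereocentre is created; C2 should keep its (S) configuration because no bond to it is made or broken, no Lewis acid is present, and the acetoxy group makes ring B too poor a donor to support ionisation of C2–O1. The step needs regioselectivity, and the substrate supplies it by symmetry: the mirror plane through the ether carbon and the C–Br carbon of the phenoxy ring makes the two ortho carbons equivalent, so either closure puts bromine at C6. It also needs chemoselectivity: the attacked carbon is ortho or para to three oxygen donors, whereas the competing five-membered closure onto ring B would engage an ester-deactivated ring, the benzyl phenyl rings are unactivated, and the product ketone is deactivated towards a second acylation.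

Step 9
Reactants: 16 (2S)-2-(4-acetoxyphenyl)-5,7-bis(benzyloxy)-6-bromochroman-4-one
Product: 17 (2S)-2-(4-acetoxyphenyl)-6-bromo-5,7-dihydroxychroman-4-one
Conditions: BCl3 (6 equiv), C6HMe5 (8 equiv), CH2Cl2, −78 °C; MeOH/CHCl3 quench at −78 °C
Reagents that add atoms: none
Why: Lewis-acid debenzylation: BCl3 cleaves the aryl benzyl ethers at −78 °C (the C5 ether assisted by chelation to the C4 carbonyl) and pentamethylbenzene traps the benzyl cation by Friedel–Crafts alkylation so that it cannot re-alkylate ring A. The aryl acetate, the bromide and the C2 centre should be untouched at this temperature, and the step is placed before the acid-labile chain is introduced.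

Step 10
Reactants: 18 (S)-citronellal [(3S)-3,7-dimethyloct-6-enal]
Product: 20 (S)-3,7-dimethyloct-6-en-1-yne, via enol nonaflate 19 (not isolated)
Conditions: C4F9SO2F (1.2 equiv), phosphazene base P2-Et (2.3 equiv), DMF, −30 °C to rt
Reagents that add atoms: nonafluorobutane-1-sulfonyl fluoride, O=S(=O)(F)C(F)(F)C(F)(F)C(F)(F)C(F)(F)F (the sulfonyl group of 19 only)
Why: One-pot enol sulfonylation and elimination: the base enolises the aldehyde, the enolate is O-sulfonylated to 19, and a second equivalent of base eliminates nonaflate to give the terminal alkyne with the same ten carbons. C3 is not a reacting centre, and its hydrogen (allylic in 19, propargylic in 20) is far less acidic than the alkyne C–H, so the configuration should be kept.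

Step 11
Reactants: 20 (S)-3,7-dimethyloct-6-en-1-yne
Product: 21 tributyl[(1E,3S)-3,7-dimethylocta-1,6-dien-1-yl]stannane
Conditions: Bu3SnH (1.2 equiv), PdCl2(PPh3)2 (2 mol %), THF, 0 °C to rt
Reagents that add atoms: tributyltin hydride, CCCC[SnH](CCCC)CCCC
Why: Palladium-catalysed syn-hydrostannylation of a terminal alkyne; the branch at the propargylic carbon directs tin to the terminal carbon and syn addition gives the (E)-alkenylstannane. The trisubstituted alkene does not react.

Step 12
Reactants: 17 (2S)-2-(4-acetoxyphenyl)-6-bromo-5,7-dihydroxychroman-4-one; 21 tributyl[(1E,3S)-3,7-dimethylocta-1,6-dien-1-yl]stannane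
Product: 22 (2S)-2-(4-acetoxyphenyl)-5,7-dihydroxy-6-[(1E,3S)-3,7-dimethylocta-1,6-dien-1-yl]chroman-4-one
Conditions: Pd(PtBu3)2 (10 mol %), 21 (1.5 equiv), 1,4-dioxane (degassed), 60 °C
Reagents that add atoms: none
Why: Stille coupling: the bulky, electron-rich zerovalent palladium complex inserts into the hindered C6–Br bond and the alkenyl group is transferred from tin with retention of the (E) geometry. No base or fluoride is added, so ring C should stay closed and the acetate in place; neither stereocentre is involved.

Step 13
Reactants: 22 (2S)-2-(4-acetoxyphenyl)-5,7-dihydroxy-6-[(1E,3S)-3,7-dimethylocta-1,6-dien-1-yl]chroman-4-one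
Product: 23 (2S)-5,7-dihydroxy-2-(4-hydroxyphenyl)-6-[(1E,3S)-3,7-dimethylocta-1,6-dien-1-yl]chroman-4-one (CNP0150993.1)
Conditions: NH4OAc (10 equiv), MeOH/H2O (4:1), rt
Reagents that add atoms: none
Why: Ammonium acetate-mediated solvolysis of a phenolic acetate at near-neutral pH; it avoids acid, which would cyclise the ortho-hydroxystyrene and the trisubstituted alkene onto the phenols, and base strong enough to open ring C, so both stereocentres should persist.

## Compound list

1 | 4-bromo-3,5-dihydroxybenzoic acid | OC(=O)c1cc(O)c(Br)c(O)c1 | starting material
2 | benzyl 3,5-bis(benzyloxy)-4-bromobenzoate | O=C(OCc1ccccc1)c1cc(OCc2ccccc2)c(Br)c(OCc2ccccc2)c1 | intermediate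
3 | 3,5-bis(benzyloxy)-4-bromo-N-methoxy-N-methylbenzamide (Weinreb amide, not isolated) | CON(C)C(=O)c1cc(OCc2ccccc2)c(Br)c(OCc2ccccc2)c1 | intermediate
4 | 1-[3,5-bis(benzyloxy)-4-bromophenyl]ethan-1-one | CC(=O)c1cc(OCc2ccccc2)c(Br)c(OCc2ccccc2)c1 | intermediate
5 | 3,5-bis(benzyloxy)-4-bromophenyl acetate (not isolated) | CC(=O)Oc1cc(OCc2ccccc2)c(Br)c(OCc2ccccc2)c1 | intermediate
6 | 3,5-bis(benzyloxy)-4-bromophenol | Oc1cc(OCc2ccccc2)c(Br)c(OCc2ccccc2)c1 | intermediate
7 | 4-acetoxybenzoic acid | CC(=O)Oc1ccc(cc1)C(O)=O | starting material
8 | potassium 3-(tert-butoxy)-3-oxopropanoate | [K+].[O-]C(=O)CC(=O)OC(C)(C)C | starting material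
9 | 4-acetoxybenzoyl chloride (not isolated) | CC(=O)Oc1ccc(cc1)C(Cl)=O | intermediate
10 | 2-(4-acetoxybenzoyl)-3-(tert-butoxy)-3-oxopropanoic acid (formed as its magnesium chelate, not isolated; its one stereocentre is labile and undefined) | CC(=O)Oc1ccc(cc1)C(=O)C(C(O)=O)C(=O)OC(C)(C)C | intermediate
11 | tert-butyl 3-(4-acetoxyphenyl)-3-oxopropanoate | CC(=O)Oc1ccc(cc1)C(=O)CC(=O)OC(C)(C)C | intermediate
12 | tert-butyl (R)-3-(4-acetoxyphenyl)-3-hydroxypropanoate | CC(C)(C)OC(=O)C[C@@H](O)c1ccc(OC(C)=O)cc1 | intermediate
13 | tert-butyl (S)-3-(4-acetoxyphenyl)-3-[3,5-bis(benzyloxy)-4-bromophenoxy]propanoate | CC(C)(C)OC(=O)C[C@@H](c1ccc(OC(C)=O)cc1)Oc1cc(OCc2ccccc2)c(Br)c(OCc2ccccc2)c1 | intermediate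
14 | (S)-3-(4-acetoxyphenyl)-3-[3,5-bis(benzyloxy)-4-bromophenoxy]propanoic acid | OC(=O)C[C@@H](c1ccc(OC(C)=O)cc1)Oc1cc(OCc2ccccc2)c(Br)c(OCc2ccccc2)c1 | intermediate
15 | (S)-3-(4-acetoxyphenyl)-3-[3,5-bis(benzyloxy)-4-bromophenoxy]propanoic trifluoroacetic anhydride (not isolated) | O=C(OC(=O)C(F)(F)F)C[C@@H](c1ccc(OC(C)=O)cc1)Oc1cc(OCc2ccccc2)c(Br)c(OCc2ccccc2)c1 | intermediate
16 | (2S)-2-(4-acetoxyphenyl)-5,7-bis(benzyloxy)-6-bromochroman-4-one | Brc1c(OCc3ccccc3)cc2c(c1OCc3ccccc3)C(=O)C[C@@H](c3ccc(OC(C)=O)cc3)O2 | intermediate
17 | (2S)-2-(4-acetoxyphenyl)-6-bromo-5,7-dihydroxychroman-4-one | Brc1c(O)cc2c(c1O)C(=O)C[C@@H](c3ccc(OC(C)=O)cc3)O2 | intermediate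
18 | (S)-citronellal, (3S)-3,7-dimethyloct-6-enal | CC(C)=CCC[C@H](C)CC=O | starting material
19 | (3S)-3,7-dimethylocta-1,6-dien-1-yl nonafluorobutane-1-sulfonate (E/Z mixture, not isolated) | CC(C)=CCC[C@H](C)C=COS(=O)(=O)C(F)(F)C(F)(F)C(F)(F)C(F)(F)F | intermediate
20 | (S)-3,7-dimethyloct-6-en-1-yne | CC(C)=CCC[C@H](C)C#C | intermediate
21 | tributyl[(1E,3S)-3,7-dimethylocta-1,6-dien-1-yl]stannane | CC(C)=CCC[C@H](C)/C=C/[Sn](CCCC)(CCCC)CCCC | intermediate
22 | (2S)-2-(4-acetoxyphenyl)-5,7-dihydroxy-6-[(1E,3S)-3,7-dimethylocta-1,6-dien-1-yl]chroman-4-one | CC(C)=CCC[C@H](C)/C=C/c1c(O)cc2c(c1O)C(=O)C[C@@H](c1ccc(OC(C)=O)cc1)O2 | intermediate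
23 | (2S)-5,7-dihydroxy-2-(4-hydroxyphenyl)-6-[(1E,3S)-3,7-dimethylocta-1,6-dien-1-yl]chroman-4-one | CC(C)=CCC[C@H](C)/C=C/c1c(O)cc2c(c1O)C(=O)C[C@@H](c1ccc(O)cc1)O2 | target

## Step count and least certain steps

Total: 13 steps. Longest linear sequence: 9 steps (steps 1, 2, 3, 6, 7, 8, 9, 12, 13). Steps 4–5 and steps 10–11 are two-step branches.

**Step 8 (key step).** The most likely failure is erosion of the C2 configuration while the acid is activated. Ionisation of the benzylic C2–O1 bond in the acidic medium, or elimination of phenol 6 from the mixed anhydride, would compete if ring closure is slowed by the bromine atom, which withdraws electron density and pushes the neighbouring benzyloxy group out of conjugation. Fallback: the stereocentre is taken out of the acylation and introduced afterwards. The route sets out from phenol 6, which is deprotonated (NaH, DMF) and opens oxetan-2-one F1 at its CH2–O carbon to give 3-[3,5-bis(benzyloxy)-4-bromophenoxy]propanoic acid F2. This acid has no stereocentre and can be cyclised under the same or more forcing Friedel–Crafts conditions, with the same symmetry argument, to 5,7-bis(benzyloxy)-6-bromochroman-4-one F3. Dehydrogenation (IBX, DMSO, 70 °C) gives 5,7-bis(benzyloxy)-6-bromo-4H-chromen-4-one F4. A catalytic asymmetric conjugate addition of 4-acetoxyphenylboronic acid F5 then sets C2 and returns to the route at 16. The conditions are Pd(OCOCF3)2 with the enantiomer of the tert-butyl pyridine-oxazoline ligand that leads to (2S), NH4PF6, water, 1,2-dichloroethane, 60 °C. The catalyst stays divalent palladium throughout, so the C–Br bond should not be touched.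

**Step 6.** What may go wrong is elimination of the activated alcohol, because the hydrogens next to the ester are acidic and antiperiplanar to the oxyphosphonium group, together with acetyl transfer from 12 to the phenoxide of 6 and partial loss of enantiomeric purity through ionisation. Fallback: the ester is replaced by a vinyl group during the substitution. The route sets out from phenol 6. 4-Formylphenyl acetate F6 is allylated with allyltributylstannane F7 under Keck conditions (Ti(OiPr)4 and the BINOL enantiomer that gives the (R)-carbinol) to 4-[(1R)-1-hydroxybut-3-en-1-yl]phenyl acetate F8. Mitsunobu reaction of F8 with 6 gives, with inversion, 4-{(1S)-1-[3,5-bis(benzyloxy)-4-bromophenoxy]but-3-en-1-yl}phenyl acetate F9, in which no acidifying group flanks the reacting carbon. Oxidative cleavage of the alkene (OsO4 cat., NaIO4, 2,6-lutidine, dioxane/water) gives (S)-3-(4-acetoxyphenyl)-3-[3,5-bis(benzyloxy)-4-bromophenoxy]propanal F10, and Pinnick oxidation (NaClO2, NaH2PO4, 2-methylbut-2-ene) returns to the route at 14.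

**Step 12.** Oxidative addition at a C–Br bond flanked by two hydroxyl groups may be slow, and the acidic phenols may protodestannylate 21 or bind palladium as phenoxides, so that the coupling stalls. Fallback: the phenols are masked for the coupling. The route sets out from 17, which is acetylated (Ac2O, pyridine, DMAP cat., 0 °C) to (2S)-2-(4-acetoxyphenyl)-6-bromo-4-oxochroman-5,7-diyl diacetate F11. Its ring is less electron-rich and has no acidic hydrogen. Stille coupling with 21 under the conditions of step 12 gives (2S)-2-(4-acetoxyphenyl)-6-[(1E,3S)-3,7-dimethylocta-1,6-dien-1-yl]-4-oxochroman-5,7-diyl diacetate F12. Solvolysis of all three phenolic acetates with NH4OAc in aqueous methanol returns to the route at 23.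

**Step 10.** The elimination of the enol sulfonate may stop short, or the strong base may equilibrate the alkyne with an allene and so erode the C3 configuration; the product is also volatile. Fallback: the alkyne and the stannane are bypassed. The route sets out from 17, which is coupled directly with (S)-3,7-dimethylocta-1,6-diene F13, the terminal alkene with the same carbon skeleton, in a Heck–Mizoroki reaction (Pd(PtBu3)2, Cy2NMe, 1,4-dioxane, 60 °C). β-Hydride elimination towards the benzylic hydrogen gives the conjugated (E)-styrene and returns to the route at 22. The price is possible competition from elimination towards C3' and the presence of an amine base next to ring C.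

## Further compounds

F1 | step 8 | oxetan-2-one (β-propiolactone, purchased) | O=C1CCO1
F2 | step 8 | 3-[3,5-bis(benzyloxy)-4-bromophenoxy]propanoic acid | OC(=O)CCOc1cc(OCc2ccccc2)c(Br)c(OCc2ccccc2)c1
F3 | step 8 | 5,7-bis(benzyloxy)-6-bromochroman-4-one | Brc1c(OCc3ccccc3)cc2c(c1OCc3ccccc3)C(=O)CCO2
F4 | step 8 | 5,7-bis(benzyloxy)-6-bromo-4H-chromen-4-one | Brc1c(OCc3ccccc3)cc2c(c1OCc3ccccc3)C(=O)C=CO2
F5 | step 8 | 4-acetoxyphenylboronic acid (purchased) | CC(=O)Oc1ccc(cc1)B(O)O
F6 | step 6 | 4-formylphenyl acetate (purchased) | CC(=O)Oc1ccc(C=O)cc1
F7 | step 6 | allyltributylstannane (purchased) | C=CC[Sn](CCCC)(CCCC)CCCC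
F8 | step 6 | 4-[(1R)-1-hydroxybut-3-en-1-yl]phenyl acetate | C=CC[C@@H](O)c1ccc(OC(C)=O)cc1
F9 | step 6 | 4-{(1S)-1-[3,5-bis(benzyloxy)-4-bromophenoxy]but-3-en-1-yl}phenyl acetate | C=CC[C@@H](c1ccc(OC(C)=O)cc1)Oc1cc(OCc2ccccc2)c(Br)c(OCc2ccccc2)c1
F10 | step 6 | (S)-3-(4-acetoxyphenyl)-3-[3,5-bis(benzyloxy)-4-bromophenoxy]propanal | O=CC[C@@H](c1ccc(OC(C)=O)cc1)Oc1cc(OCc2ccccc2)c(Br)c(OCc2ccccc2)c1
F11 | step 12 | (2S)-2-(4-acetoxyphenyl)-6-bromo-4-oxochroman-5,7-diyl diacetate | Brc1c(OC(C)=O)cc2c(c1OC(C)=O)C(=O)C[C@@H](c3ccc(OC(C)=O)cc3)O2
F12 | step 12 | (2S)-2-(4-acetoxyphenyl)-6-[(1E,3S)-3,7-dimethylocta-1,6-dien-1-yl]-4-oxochroman-5,7-diyl diacetate | CC(C)=CCC[C@H](C)/C=C/c1c(OC(C)=O)cc2c(c1OC(C)=O)C(=O)C[C@@H](c1ccc(OC(C)=O)cc1)O2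
F13 | step 10 | (S)-3,7-dimethylocta-1,6-diene (purchased) | CC(C)=CCC[C@H](C)C=C
A1 | alternative 1 | (2S)-2-[4-(tert-butyldimethylsilyloxy)phenyl]-5,7-dihydroxy-6-[(1E,3S)-3,7-dimethylocta-1,6-dien-1-yl]chroman-4-one | CC(C)=CCC[C@H](C)/C=C/c1c(O)cc2c(c1O)C(=O)C[C@@H](c1ccc(O[Si](C)(C)C(C)(C)C)cc1)O2
A2 | alternative 1 | (S)-5-bromo-2-[4-(tert-butyldimethylsilyloxy)phenyl]-2,3-dihydro-4H-pyran-4-one | O=C1C[C@@H](c2ccc(O[Si](C)(C)C(C)(C)C)cc2)OC=C1Br
A3 | alternative 1 | 1-methoxy-2-[(1E,3S)-3,7-dimethylocta-1,6-dien-1-yl]-1,3-bis(trimethylsilyloxy)buta-1,3-diene | COC(O[Si](C)(C)C)=C(/C=C/[C@@H](C)CCC=C(C)C)C(=C)O[Si](C)(C)C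
A4 | alternative 2 | (2S)-6-bromo-5,7-bis(triisopropylsilyloxy)-2-[4-(triisopropylsilyloxy)phenyl]chroman-4-one | Brc1c(O[Si](C(C)C)(C(C)C)C(C)C)cc2c(c1O[Si](C(C)C)(C(C)C)C(C)C)C(=O)C[C@@H](c1ccc(O[Si](C(C)C)(C(C)C)C(C)C)cc1)O2
A5 | alternative 2 | 1-{3-bromo-2,4-bis(triisopropylsilyloxy)-6-[4-(triisopropylsilyloxy)benzyloxy]phenyl}-2-diazoethan-1-one | [N-]=[N+]=CC(=O)c1c(OCc2ccc(O[Si](C(C)C)(C(C)C)C(C)C)cc2)cc(O[Si](C(C)C)(C(C)C)C(C)C)c(Br)c1O[Si](C(C)C)(C(C)C)C(C)C
A6 | alternative 3 | (2S)-5,7-bis(methoxymethoxy)-2-[4-(methoxymethoxy)phenyl]-6-[(1E,3S)-3,7-dimethylocta-1,6-dien-1-yl]chroman-4-one | CC(C)=CCC[C@H](C)/C=C/c1c(OCOC)cc2c(c1OCOC)C(=O)C[C@@H](c1ccc(OCOC)cc1)O2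
A7 | alternative 3 | (S)-1-{3-[(1E,3S)-3,7-dimethylocta-1,6-dien-1-yl]-6-fluoro-2,4-bis(methoxymethoxy)phenyl}-3-hydroxy-3-[4-(methoxymethoxy)phenyl]propan-1-one | CC(C)=CCC[C@H](C)/C=C/c1c(OCOC)cc(F)c(c1OCOC)C(=O)C[C@H](O)c1ccc(OCOC)cc1
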